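The runs are simulated with made-up constants; scatter was added.

How much target stands at the end when the same charges go in by different routes?

in all of them: rival reagent 1.05 M
- dusk: substrate 0.21 M; coupling partner 0.252 M; run made earlier
- noon: substrate 0.10 M; coupling partner 0.252 M; run made earlier
- winter: substrate 0.16 M; coupling partner 0.252 M; run made earlier
- gamma: substrate 0.21 M (fed, over 15 h); coupling partner 0.252 M; all else is in the flask from the start; the feed brings no volume worth counting; time 3.0 d
- alpha: substrate 0.21 M; coupling partner 0.252 M; everything together at the start; time 3.0 d
- delta: substrate 0.21 M; coupling partner 0.252 M (fed, over 2.5 d); all else is in the flask from the start; the feed brings no volume worth counting; time 3.0 d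
- beta: substrate 0.21 M (fed, over 2.5 d); coupling partner 0.252 M; all else is in the flask from the start; the feed brings no volume worth counting; time 3.0 d

| run | time / d | target / % | substrate / % |
|---|---|---|---|
| dusk | 0.250 | 16.1 | 0 |
| dusk | 0.833 | 9.6 | 0.2 |
| dusk | 1.25 | 9.3 | 0.4 |
| dusk | 2.00 | 9.1 | 0.4 |
| dusk | 3.00 | 9.3 | 0 |
| noon | 0.333 | 13.1 | 0.7 |
| noon | 0.833 | 9.5 | 0 |
| noon | 1.67 | 8.8 | 0.6 |
| noon | 2.50 | 9.4 | 0 |
| noon | 4.00 | 8.2 | 0 |
| winter | 0.250 | 15.8 | 0.3 |
| winter | 0.500 | 11.0 | 0.2 |
| winter | 1.04 | 9.3 | 0 |
| winter | 2.08 | 8.7 | 0.4 |
| winter | 4.00 | 8.7 | 0 |

(standard deviation of a reading: 0.3 percentage points)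

- the best flask by amount of target, in percent of the substrate charged; "all alike" if 1.5 percentage points covers them all (gamma / alpha / delta / beta / all alike)
- amount of target at the end, in percent of the substrate charged, gamma
- amount of target at the end, in percent of the substrate charged, alpha
- amount of target at the end, in percent of the substrate charged, delta
- amount of target at the end, in percent of the substrate charged, beta



The winter run reads 15.8% of target at 0.250 d and 11.0% at 0.500 d, then holds near 8.70%. So target is relaxing towards a level, and the excess read from the first two points falls at 4.51 d⁻¹. Run back to zero time, this gives a first-formed target of 30.6%. The plateau fraction φ, the plateau target divided by the target first formed, is then 0.284, a reading with the scatter of these few points.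

Two chemists read this differently. The first sees thermodynamic control. The relaxation half-life of 0.154 d is shorter than the time, so, the first argues, every flask reaches its plateau and the route drops out.

The second sees kinetic control one step earlier. In this view end target is φ times whatever substrate coupled, and the rest of the substrate was lost to the rival reagent at c(coupling partner)/c(rival reagent) = 0.240. That gives a selectivity factor of 1.84. The winter run reads 0.3% of substrate already at 0.250 d, so the second takes that as the time the substrate has in delta. The partner fed into delta by then is 0.0252 M, so the coupled share drops and the second expects about 1.20% of target. For beta the runs are silent on whether the rival reagent lasts. If it fades early, late substrate meets the partner unopposed, and target approaches φ itself, 28.4%.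

The forecast takes the first side: 9.2% for gamma, 9.2% for alpha, 9.1% for delta, 9.4% for beta, and all alike, since “the addition order shouldn't matter once there is time to relax”.

The flasks give 22.5% in gamma, 8.75% in alpha, 0.364% in delta and 27.0% in beta, so beta is best. The first chemist's plateau holds in alpha, where the charges go in together: the forecast's 9.2% against 8.75% in the flask.

    coupling partner + target → over-reaction product (k = 0.0250 M⁻¹ h⁻¹)
    substrate + coupling partner → target (k = 5.00 M⁻¹ h⁻¹)
    rival reagent → decomposed reagent (k = 0.390 h⁻¹)
    substrate + rival reagent → side product (k = 2.40 M⁻¹ h⁻¹)
    target ⇌ isomer of the product (K = 2.50, k = 0.170 h⁻¹)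

Beta beats delta by 27 percentage points through the turning of substrate and rival reagent into side product, acting together with the way back from isomer to target. With the former struck out the gap is −0.32 points, with the latter 2.3 points. Beta turns 4.18% of the substrate into side product, so φ times the remainder gives 27.2%, against 27.0% of target in the flask. The neighbour like delta with 0.26 M of rival reagent makes 56.8% of side product, so φ times the remainder gives 12.3%, and that flask holds 11.7% of target.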